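Numbering: C1 = methyl-bearing fusion carbon, C2–C3 = CH2, C4 = isopropyl carbinol, C5 = fusion CH, C6 = ester carbon, C7 = CH2, C8(Me)–C9 = epoxide, C10 = carbinol; five-membered ring C1–C5, seven-membered ring C1, C5–C10.
Retrosynthesis cuts, in this order: the C6–O acyl bond, C5–H with C6–O (hydroboration of a C5=C6 alkene), the C4–isopropyl bond (C4 enone), the C4–O bond (allylic oxidation), the epoxide oxygen, the C5=C6 bond (carbonyl coupling) and the C1–C10 bond (aldol).
Enabling feature: C5 and C6 are neighbours in the seven-membered ring; C5 can be the carbonyl of a 2,2-disubstituted cyclopentanone next to quaternary C1, C6 can be an aldehyde, and the cis C8=C9 alkene of the tether holds the two carbonyls together, so a McMurry coupling closes the seven-membered ring as the C5=C6 alkene.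
Forward: the five-membered ring comes from 2-methylcyclopentanone; a (Z)-enal made from 4-methyl-5,6-dihydro-2H-pyran-2-one is joined at C1–C10 by aldol addition; the seven-membered ring closes at C5=C6; then epoxide, C4 ketone, isopropyl, hydroboration and angelate follow.
Stereochemistry: C1 and C10 from a catalyst-controlled, chair-type aldol addition; C8/C9 from epoxidation directed by the C10 hydroxyl; C4 from organocerium addition anti to the C1 methyl; C5/C6 from syn hydroboration anti to the C1 methyl.

Key step: step 10

Assumption: in step 6 the (4S,5S) phosphoramide is taken to select the aldehyde face that leads to the (R) carbinol, by analogy with unsubstituted cyclic enolates; should the sense be the opposite, the (4R,5R) catalyst is used and nothing else changes.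

Step 1
Reactants: 1 4-methyl-5,6-dihydro-2H-pyran-2-one
Product: 2 (2Z)-5-hydroxy-N-methoxy-N,3-dimethylpent-2-enamide
Conditions: MeNH(OMe)·HCl, AlMe3, CH2Cl2, 0 °C to rt; aq. potassium sodium tartrate; used at once
Reagents that add atoms: N,O-dimethylhydroxylamine hydrochloride, CNOC.Cl
Why: Aminolysis of the unsaturated lactone by the aluminium amide (Weinreb amide formation) opens the ring at the acyl carbon without touching the trisubstituted alkene, so the ring-enforced Z geometry should be carried into the chain.

Step 2
Reactants: 2 (2Z)-5-hydroxy-N-methoxy-N,3-dimethylpent-2-enamide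
Product: 3 (2Z)-N-methoxy-N,3-dimethyl-5-(triethylsilyloxy)pent-2-enamide
Conditions: Et3SiCl, imidazole, CH2Cl2, 0 °C
Reagents that add atoms: chlorotriethylsilane, CC[Si](Cl)(CC)CC
Why: Silyl ether formation under mild base caps the primary hydroxyl before it can relactonise onto the amide, with a group that can later be removed beside a hindered secondary silyl ether.

Step 3
Reactants: 3 (2Z)-N-methoxy-N,3-dimethyl-5-(triethylsilyloxy)pent-2-enamide
Product: 5 (2Z)-3-methyl-5-(triethylsilyloxy)pent-2-enal, via aluminium hemiaminal 4 (not isolated)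
Conditions: i-Bu2AlH, THF, −78 °C; aq. potassium sodium tartrate
Reagents that add atoms: none
Why: Hydride reduction of a Weinreb amide stops at the chelated tetrahedral intermediate, which releases the (Z)-enal only on work-up, so over-reduction and alkene isomerisation should be avoided.

Step 4
Reactants: 6 2-methylcyclopentan-1-one (racemic)
Product: 7 trimethyl[(2-methylcyclopent-1-en-1-yl)oxy]silane
Conditions: Me3SiCl, NaI, Et3N, MeCN, rt; distillation
Reagents that add atoms: chlorotrimethylsilane, C[Si](C)(C)Cl
Why: Equilibrating silylation (silyl enol ether formation with Me3SiI made in the flask) should favour the tetrasubstituted enol ether, which fixes the enolate at the methyl-bearing carbon and erases the stereocentre of the racemic ketone.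

Step 5
Reactants: 7 trimethyl[(2-methylcyclopent-1-en-1-yl)oxy]silane
Product: 8 trichloro[(2-methylcyclopent-1-en-1-yl)oxy]silane
Conditions: SiCl4, Hg(OAc)2 (1 mol %), CH2Cl2, rt; distillation
Reagents that add atoms: silicon tetrachloride, Cl[Si](Cl)(Cl)Cl
Why: Hg(OAc)2-catalysed silyl exchange (trans-silylation of an enol silane) should convert the trimethylsilyl enol ether into the trichlorosilyl enolate without loss of regiochemistry, Me3SiCl being removed on distillation.

Step 6
Reactants: 8 trichloro[(2-methylcyclopent-1-en-1-yl)oxy]silane; 5 (2Z)-3-methyl-5-(triethylsilyloxy)pent-2-enal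
Product: 10 (2R)-2-[(1R,2Z)-1-hydroxy-3-methyl-5-(triethylsilyloxy)pent-2-en-1-yl]-2-methylcyclopentan-1-one, via trichlorosilyl aldolate 9 (not isolated)
Conditions: (4S,5S)-1,3-dimethyl-4,5-diphenyl-2-(piperidin-1-yl)-1,3,2-diazaphospholidine 2-oxide (10 mol %), CH2Cl2, −78 °C; sat. aq. NaHCO3
Reagents that add atoms: none
Why: Proposed new method: the chiral phosphoramide binds the trichlorosilyl enolate to give a cationic hexacoordinate siliconate that holds aldehyde and enolate in a closed chair (Zimmerman–Traxler) transition state, so the ring-locked E(O) enolate should place the C10 hydroxyl anti to the ring CH2 and syn to the methyl (the required C1/C10 relative configuration at the new quaternary centre) while the diamine backbone selects the aldehyde face (absolute configuration); the closest known reaction is the phosphoramide-catalysed anti-selective aldol addition of trichlorosilyl enolates of unsubstituted cyclic ketones to enals, not yet shown for a tetrasubstituted enolate.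

Step 7
Reactants: 10 (2R)-2-[(1R,2Z)-1-hydroxy-3-methyl-5-(triethylsilyloxy)pent-2-en-1-yl]-2-methylcyclopentan-1-one
Product: 11 (2R)-2-[(1R,2Z)-1-(tert-butyldimethylsilyloxy)-3-methyl-5-(triethylsilyloxy)pent-2-en-1-yl]-2-methylcyclopentan-1-one
Conditions: t-BuMe2SiOTf, 2,6-lutidine, CH2Cl2, −78 to 0 °C
Reagents that add atoms: tert-butyldimethylsilyl trifluoromethanesulfonate, CC(C)(C)[Si](C)(C)OS(=O)(=O)C(F)(F)F
Why: Silyl ether formation with a silyl triflate and a hindered pyridine base should cap the neopentylic secondary alcohol under conditions too weakly basic for retro-aldol cleavage.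

Step 8
Reactants: 11 (2R)-2-[(1R,2Z)-1-(tert-butyldimethylsilyloxy)-3-methyl-5-(triethylsilyloxy)pent-2-en-1-yl]-2-methylcyclopentan-1-one
Product: 12 (2R)-2-[(1R,2Z)-1-(tert-butyldimethylsilyloxy)-5-hydroxy-3-methylpent-2-en-1-yl]-2-methylcyclopentan-1-one
Conditions: pyridinium p-toluenesulfonate (cat.), MeOH/CH2Cl2, 0 °C
Reagents that add atoms: none
Why: Acid-catalysed methanolysis (selective desilylation) should remove the primary triethylsilyl ether much faster than the hindered secondary tert-butyldimethylsilyl ether.

Step 9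
Reactants: 12 (2R)-2-[(1R,2Z)-1-(tert-butyldimethylsilyloxy)-5-hydroxy-3-methylpent-2-en-1-yl]-2-methylcyclopentan-1-one
Product: 13 (3Z,5R)-5-(tert-butyldimethylsilyloxy)-3-methyl-5-[(1R)-1-methyl-2-oxocyclopentyl]pent-3-enal
Conditions: Dess–Martin periodinane, NaHCO3, CH2Cl2, 0 °C; used at once
Reagents that add atoms: none
Why: Buffered Dess–Martin oxidation should convert the homoallylic alcohol into the β,γ-unsaturated aldehyde under neutral conditions that do not move the C8=C9 alkene into conjugation.

Step 10
Reactants: 13 (3Z,5R)-5-(tert-butyldimethylsilyloxy)-3-methyl-5-[(1R)-1-methyl-2-oxocyclopentyl]pent-3-enal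
Product: 15 tert-butyl{[(8R,8aS)-6,8a-dimethyl-1,2,3,5,8,8a-hexahydroazulen-8-yl]oxy}dimethylsilane (C5=C6 and C8=C9 diene with C10 silyl ether), via titanium pinacolate 14 (not isolated)
Conditions: TiCl3(DME)1.5, Zn–Cu couple, DME, reflux; 13 added by syringe pump over ca. 30 h (high dilution)
Reagents that add atoms: none
Why: Low-valent titanium made from TiCl3(DME)1.5 and Zn–Cu transfers an electron to each carbonyl, the aldehyde and ketone ketyls couple on the metal to the cyclic titanium pinacolate 14, and on heating both oxygens are given up to the oxophilic metal, leaving the C5=C6 alkene. The closest known reaction is the intramolecular McMurry keto-aldehyde coupling that gives seven-membered and larger trisubstituted cycloalkenes. The seven-membered ring closes by 7-exo-trig attack of the C6 ketyl on the C5 carbonyl across the five-atom tether C7–C8=C9–C10–C1. No stereocentre is formed in the product, since both carbinol centres of the pinacolate are lost on deoxygenation and the ring can hold only a cis alkene; quaternary C1 and the silyl-protected C10 cannot epimerise. The step needs ring closure to win over intermolecular coupling, which the cis C8=C9 alkene in the tether and slow addition at high dilution should secure. It also needs the allylic silyl ether and the β,γ-unsaturated aldehyde to survive, which is why the aldehyde is made fresh and is consumed as it is added.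

Step 11
Reactants: 15 tert-butyl{[(8R,8aS)-6,8a-dimethyl-1,2,3,5,8,8a-hexahydroazulen-8-yl]oxy}dimethylsilane
Product: 16 (8R,8aS)-6,8a-dimethyl-1,2,3,5,8,8a-hexahydroazulen-8-ol (dienol, C10–OH)
Conditions: Bu4NF, THF, rt
Reagents that add atoms: none
Why: Fluoride-induced desilylation should free the C10 allylic hydroxyl needed to direct the next step, nothing else in the diene being fluoride-sensitive.

Step 12
Reactants: 16 (8R,8aS)-6,8a-dimethyl-1,2,3,5,8,8a-hexahydroazulen-8-ol
Product: 17 (1S,8R,9S,10S)-epoxy alcohol: 16 with the C8=C9 alkene converted into an oxirane cis to the C10 hydroxyl, C5=C6 alkene kept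
Conditions: VO(acac)2 (5 mol %), t-BuOOH, CH2Cl2, 0 °C
Reagents that add atoms: tert-butyl hydroperoxide, CC(C)(C)OO
Why: Hydroxyl-directed epoxidation: the vanadium alkoxide of the C10 hydroxyl should deliver the peroxide oxygen to the allylic C8=C9 alkene on the hydroxyl-bearing face (syn selectivity, as in cyclohept-2-enols) much faster than to the homoallylic C5=C6 alkene, setting C8 and C9.

Step 13
Reactants: 17 (1S,8R,9S,10S)-epoxy alcohol
Product: 18 C10 triethylsilyl ether of 17
Conditions: Et3SiOTf, 2,6-lutidine, CH2Cl2, −78 °C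
Reagents that add atoms: triethylsilyl trifluoromethanesulfonate, CC[Si](CC)(CC)OS(=O)(=O)C(F)(F)F
Why: Silyl ether formation at low temperature should cap the hindered hydroxyl next to the epoxide so that the later oxidation and acylation steps cannot reach it.

Step 14
Reactants: 18 C10 triethylsilyl ether of 17
Product: 19 C4 allylic alcohol: 18 hydroxylated at C4 (C4 configuration not controlled)
Conditions: SeO2 (0.3 equiv), t-BuOOH, CH2Cl2, rt
Reagents that add atoms: selenium dioxide, O=[Se]=O; tert-butyl hydroperoxide, CC(C)(C)OO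
Why: Riley allylic oxidation (ene reaction of SeO2 at the less substituted C6, then [2,3]-sigmatropic shift) should hydroxylate the ring CH2 on the more substituted alkene carbon, C4, and return the C5=C6 alkene, the C4 configuration being irrelevant because this carbinol is oxidised next.

Step 15
Reactants: 19 C4 allylic alcohol
Product: 20 C4 enone: alkylidenecyclopentanone with C4=O conjugated to C5=C6, (1S,8R,9S,10S)
Conditions: Dess–Martin periodinane, NaHCO3, CH2Cl2, 0 °C
Reagents that add atoms: none
Why: Dess–Martin oxidation of the secondary allylic alcohol should give the enone without acid or base that could open the epoxide.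

Step 16
Reactants: 20 C4 enone
Product: 21 (1S,4R,8R,9S,10S)-tertiary allylic alcohol: 20 after addition of isopropyl to C4 (C4–OH β, isopropyl α)
Conditions: i-PrMgCl, CeCl3, THF, −78 °C; H2O
Reagents that add atoms: isopropylmagnesium chloride, CC(C)[Mg]Cl
Why: Organocerium addition (Grignard reagent transmetallated to CeCl3) should add 1,2 to the enone without conjugate addition, enolisation or β-hydride reduction, approaching C4 anti to the pseudoaxial C1 methyl so that isopropyl ends up α and hydroxyl β.

Step 17
Reactants: 21 (1S,4R,8R,9S,10S)-tertiary allylic alcohol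
Product: 23 (1S,4R,5S,6S,8R,9S,10S)-8,9-epoxy-10-(triethylsilyloxy)-trans-daucane-4,6-diol (C5–H α, C6–OH α), via C6 alkylborane 22 (not isolated)
Conditions: BH3·THF, THF, 0 °C to rt; then NaOH, H2O2, 0 °C
Reagents that add atoms: hydrogen peroxide, OO
Why: Hydroboration–oxidation: borane should add syn and anti-Markovnikov (boron to C6, hydrogen to C5) on the alkene face opposite the C1 methyl and the C4 oxygen, and oxidation with retention then gives the trans ring fusion and the α C6 hydroxyl in one operation.

Step 18
Reactants: 23 (1S,4R,5S,6S,8R,9S,10S)-8,9-epoxy-10-(triethylsilyloxy)-trans-daucane-4,6-diol; 24 angelic acid, (2Z)-2-methylbut-2-enoic acid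
Product: 26 10-O-triethylsilyl ether of the target, via mixed anhydride 25 (not isolated)
Conditions: 2,4,6-trichlorobenzoyl chloride, Et3N, toluene, rt, filtered; then 23, toluene, 80 °C
Reagents that add atoms: none
Why: Yamaguchi esterification through the mixed 2,4,6-trichlorobenzoic anhydride should acylate the only reactive hydroxyl (C6; C4 is tertiary, C10 is silylated) under amine-free heating that keeps the angelate from isomerising to the tiglate.

Step 19
Reactants: 26 10-O-triethylsilyl ether of the target
Product: 27 target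
Conditions: Bu4NF, AcOH, THF, 0 °C to rt
Reagents that add atoms: none
Why: Buffered fluoride desilylation should cleave the triethylsilyl ether without acyl migration, epoxide opening or angelate isomerisation.

Compound list
1 | 4-methyl-5,6-dihydro-2H-pyran-2-one | CC1=CC(=O)OCC1 | starting material
2 | (2Z)-5-hydroxy-N-methoxy-N,3-dimethylpent-2-enamide | CON(C)C(=O)/C=C(/C)CCO | intermediate
3 | (2Z)-N-methoxy-N,3-dimethyl-5-(triethylsilyloxy)pent-2-enamide | CON(C)C(=O)/C=C(/C)CCO[Si](CC)(CC)CC | intermediate
4 | O-(diisobutylaluminio) N-methoxy-N-methyl hemiaminal of 3 (not isolated) | CON(C)C(O[Al](CC(C)C)CC(C)C)/C=C(/C)CCO[Si](CC)(CC)CC | intermediate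
5 | (2Z)-3-methyl-5-(triethylsilyloxy)pent-2-enal | O=C/C=C(/C)CCO[Si](CC)(CC)CC | intermediate
6 | 2-methylcyclopentan-1-one (racemic) | CC1CCCC1=O | starting material
7 | trimethyl[(2-methylcyclopent-1-en-1-yl)oxy]silane | CC1=C(O[Si](C)(C)C)CCC1 | intermediate
8 | trichloro[(2-methylcyclopent-1-en-1-yl)oxy]silane | CC1=C(O[Si](Cl)(Cl)Cl)CCC1 | intermediate
9 | trichlorosilyl ether of aldol 10 (not isolated) | CC[Si](CC)(CC)OCC/C(C)=C\[C@@H](O[Si](Cl)(Cl)Cl)[C@@]1(C)CCCC1=O | intermediate
10 | (2R)-2-[(1R,2Z)-1-hydroxy-3-methyl-5-(triethylsilyloxy)pent-2-en-1-yl]-2-methylcyclopentan-1-one | CC[Si](CC)(CC)OCC/C(C)=C\[C@@H](O)[C@@]1(C)CCCC1=O | intermediate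
11 | (2R)-2-[(1R,2Z)-1-(tert-butyldimethylsilyloxy)-3-methyl-5-(triethylsilyloxy)pent-2-en-1-yl]-2-methylcyclopentan-1-one | CC[Si](CC)(CC)OCC/C(C)=C\[C@@H](O[Si](C)(C)C(C)(C)C)[C@@]1(C)CCCC1=O | intermediate
12 | (2R)-2-[(1R,2Z)-1-(tert-butyldimethylsilyloxy)-5-hydroxy-3-methylpent-2-en-1-yl]-2-methylcyclopentan-1-one | OCC/C(C)=C\[C@@H](O[Si](C)(C)C(C)(C)C)[C@@]1(C)CCCC1=O | intermediate
13 | (3Z,5R)-5-(tert-butyldimethylsilyloxy)-3-methyl-5-[(1R)-1-methyl-2-oxocyclopentyl]pent-3-enal | O=CC/C(C)=C\[C@@H](O[Si](C)(C)C(C)(C)C)[C@@]1(C)CCCC1=O | intermediate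
14 | cyclic divalent-titanium C5,C6-diolate (pinacolate) of the closed bicycle (not isolated) | CC1=C[C@@H](O[Si](C)(C)C(C)(C)C)[C@@]2(C)CCCC23O[Ti]OC3C1 | intermediate
15 | tert-butyl{[(8R,8aS)-6,8a-dimethyl-1,2,3,5,8,8a-hexahydroazulen-8-yl]oxy}dimethylsilane | CC1=C[C@@H](O[Si](C)(C)C(C)(C)C)[C@@]2(C)CCCC2=CC1 | intermediate
16 | (8R,8aS)-6,8a-dimethyl-1,2,3,5,8,8a-hexahydroazulen-8-ol | CC1=C[C@@H](O)[C@@]2(C)CCCC2=CC1 | intermediate
17 | (1S,8R,9S,10S)-epoxy alcohol: 16 with C8=C9 as oxirane cis to C10–OH | C[C@]12O[C@H]1[C@@H](O)[C@@]1(C)CCCC1=CC2 | intermediate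
18 | C10 triethylsilyl ether of 17 | C[C@]12O[C@H]1[C@@H](O[Si](CC)(CC)CC)[C@@]1(C)CCCC1=CC2 | intermediate
19 | C4 allylic alcohol of 18 (C4 epimers) | C[C@]12O[C@H]1[C@@H](O[Si](CC)(CC)CC)[C@@]1(C)CCC(O)C1=CC2 | intermediate
20 | C4 enone (alkylidenecyclopentanone), (1S,8R,9S,10S) | C[C@]12O[C@H]1[C@@H](O[Si](CC)(CC)CC)[C@@]1(C)CCC(=O)C1=CC2 | intermediate
21 | (1S,4R,8R,9S,10S)-tertiary allylic alcohol with C4–OH β and isopropyl α | C[C@]12O[C@H]1[C@@H](O[Si](CC)(CC)CC)[C@@]1(C)CC[C@@](O)(C(C)C)C1=CC2 | intermediate
22 | C6 α-alkylborane of 21 (boron on C6, hydrogen on C5; not isolated) | B[C@H]1C[C@@]2(C)O[C@H]2[C@@H](O[Si](CC)(CC)CC)[C@@]2(C)CC[C@@](O)(C(C)C)[C@H]12 | intermediate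
23 | (1S,4R,5S,6S,8R,9S,10S)-8,9-epoxy-10-(triethylsilyloxy)-trans-daucane-4,6-diol | O[C@H]1C[C@@]2(C)O[C@H]2[C@@H](O[Si](CC)(CC)CC)[C@@]2(C)CC[C@@](O)(C(C)C)[C@H]12 | intermediate
24 | angelic acid, (2Z)-2-methylbut-2-enoic acid | C/C=C(/C)C(=O)O | starting material
25 | (2Z)-2-methylbut-2-enoic 2,4,6-trichlorobenzoic anhydride (not isolated) | C/C=C(/C)C(=O)OC(=O)c1c(Cl)cc(Cl)cc1Cl | intermediate
26 | 10-O-triethylsilyl ether of the target | C/C=C(/C)C(=O)O[C@H]1C[C@@]2(C)O[C@H]2[C@@H](O[Si](CC)(CC)CC)[C@@]2(C)CC[C@@](O)(C(C)C)[C@H]12 | intermediate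
27 | (1S,4R,5S,6S,8R,9S,10S)-6-angeloyloxy-8,9-epoxy-trans-daucane-4,10-diol | C/C=C(/C)C(=O)O[C@H]1C[C@@]2(C)O[C@H]2[C@@H](O)[C@@]2(C)CC[C@@](O)(C(C)C)[C@H]12 | target

Total step count: 19.
Longest linear sequence: 17 steps (steps 1–3 and 6–19, from lactone 1).

The three steps most likely to fail

Step 6 (Proposed new method). The hindered tetrasubstituted enolate may add slowly, so that an uncatalysed pathway through a boat transition state erodes both diastereo- and enantioselectivity, and the adduct may revert by retro-aldol cleavage. The fallback uses known chemistry, sets out from silyl enol ether 7 and enal 5 and returns at aldol 10. MeLi in THF at 0 °C would cleave 7 to the regiodefined lithium enolate, ZnCl2 would give the zinc enolate, and addition of 5 at −78 °C through the closed chair transition state should give the anti aldol as a racemate, that is 10 together with the enantiomer of aldol 10 F1. Esterification with (S)-2-methoxy-2-phenylacetic acid (dicyclohexylcarbodiimide, 4-(dimethylamino)pyridine) would give two diastereomeric esters, the (S)-2-methoxy-2-phenylacetate of aldol 10 F2 and the (S)-2-methoxy-2-phenylacetate of the enantiomer of aldol 10 F3, to be separated by chromatography. Methanolysis of F2 (K2CO3, MeOH, 0 °C) would return 10 as a single enantiomer.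

Step 17. Facial selectivity may be poor because the α isopropyl group on C4 competes with the β methyl on C1, which would give the cis-fused isomer; the epoxide may also be partly reduced by borane. The fallback changes the order of events so that hydroboration precedes the isopropyl addition; it sets out from enone 20 and returns at 26. Luche reduction (NaBH4, CeCl3·7H2O, MeOH, −78 °C), with hydride entering anti to the C1 methyl, should give the C4 β-allylic alcohol F4. NaH and 4-methoxybenzyl chloride in DMF would give the C4 4-methoxybenzyl ether F5. Hydroboration–oxidation (BH3·THF; NaOH, H2O2), now with the C1 methyl and the C4 ether both on the β face and only hydrogen on the α face of C4, should give the trans-fused C6 α-alcohol F6. Yamaguchi esterification with mixed anhydride 25 would give the C6 angelate F7, 2,3-dichloro-5,6-dicyano-1,4-benzoquinone would remove the benzyl ether to give the C4 alcohol F8, and Dess–Martin oxidation would give the C4 ketone F9. Addition of i-PrMgCl/CeCl3 at −78 °C to this saturated, trans-fused ketone, anti to the C1 methyl, should then give 26.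

Step 10. Intermolecular coupling may compete with ring closure, the allylic silyloxy group may be lost reductively at reflux, and the β,γ-alkene of the aldehyde may migrate before coupling. The fallback splits the coupling into a low-temperature pinacol closure and a separate deoxygenation; it sets out from keto aldehyde 13 and returns at diene 15. SmI2 (THF, −78 °C, high dilution) should close the ring to the cis C5,C6-diol F10, 1,1′-thiocarbonyldiimidazole (toluene, heat) would give the cyclic thionocarbonate F11, and Corey–Winter fragmentation with 1,3-dimethyl-2-phenyl-1,3,2-diazaphospholidine (40 °C) should give 15.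

Further compounds
F1 | step 6 | enantiomer of aldol 10, (2S)-2-[(1S,2Z)-1-hydroxy-3-methyl-5-(triethylsilyloxy)pent-2-en-1-yl]-2-methylcyclopentan-1-one | CC[Si](CC)(CC)OCC/C(C)=C\[C@H](O)[C@]1(C)CCCC1=O
F2 | step 6 | (S)-2-methoxy-2-phenylacetate of aldol 10 | CC[Si](CC)(CC)OCC/C(C)=C\[C@@H](OC(=O)[C@@H](OC)c1ccccc1)[C@@]1(C)CCCC1=O
F3 | step 6 | (S)-2-methoxy-2-phenylacetate of the enantiomer of aldol 10 | CC[Si](CC)(CC)OCC/C(C)=C\[C@H](OC(=O)[C@@H](OC)c1ccccc1)[C@]1(C)CCCC1=O
F4 | step 17 | C4 β-allylic alcohol, (1S,4S,8R,9S,10S) | C[C@]12O[C@H]1[C@@H](O[Si](CC)(CC)CC)[C@@]1(C)CC[C@H](O)C1=CC2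
F5 | step 17 | C4 4-methoxybenzyl ether of F4 | C[C@]12O[C@H]1[C@@H](O[Si](CC)(CC)CC)[C@@]1(C)CC[C@H](OCc3ccc(OC)cc3)C1=CC2
F6 | step 17 | trans-fused C6 α-alcohol with C4 4-methoxybenzyl ether | O[C@H]1C[C@@]2(C)O[C@H]2[C@@H](O[Si](CC)(CC)CC)[C@@]2(C)CC[C@H](OCc3ccc(OC)cc3)[C@H]12
F7 | step 17 | C6 angelate of F6 | C/C=C(/C)C(=O)O[C@H]1C[C@@]2(C)O[C@H]2[C@@H](O[Si](CC)(CC)CC)[C@@]2(C)CC[C@H](OCc3ccc(OC)cc3)[C@H]12
F8 | step 17 | C4 alcohol with C6 angelate | C/C=C(/C)C(=O)O[C@H]1C[C@@]2(C)O[C@H]2[C@@H](O[Si](CC)(CC)CC)[C@@]2(C)CC[C@H](O)[C@H]12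
F9 | step 17 | C4 ketone with C6 angelate | C/C=C(/C)C(=O)O[C@H]1C[C@@]2(C)O[C@H]2[C@@H](O[Si](CC)(CC)CC)[C@@]2(C)CCC(=O)[C@H]12
F10 | step 10 | cis C5,C6-diol of the closed bicycle with C10 silyl ether | CC1=C[C@@H](O[Si](C)(C)C(C)(C)C)[C@@]2(C)CCCC2(O)C(O)C1
F11 | step 10 | cyclic C5,C6-thionocarbonate of F10 | CC1=C[C@@H](O[Si](C)(C)C(C)(C)C)[C@@]2(C)CCCC23OC(=S)OC3C1
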